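At the time of reading, 150 s, the flask has behind it a charge of less free catalyst than either earlier run, so the runs must first be put on the flask's clock.

| setting | north-east | north-west | flask |
|---|---|---|---|
| substrate | 0.029 M | 0.029 M | 0.029 M |
| free catalyst | 0.7 mol% | 1.1 mol% | 0.5 mol% |
| remark | run made earlier | run made earlier |  |
| time |  |  | 2.5 min |

| run | time / s | product / % | crystals / % | substrate / % |
|---|---|---|---|---|
| north-east | 10.0 | 11 | 5 | 80 |
| north-east | 30.0 | 30 | 26 | 46 |
| north-east | 60.0 | 54 | 47 | 20 |
| north-east | 80.0 | 62 | 60 | 12 |
| north-east | 120 | 79 | 74 | 3 |
| north-west | 10.0 | 16 | 11 | 74 |
| north-west | 20.0 | 33 | 25 | 50 |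
| north-west | 30.0 | 46 | 41 | 34 |
| north-west | 60.0 | 71 | 72 | 8 |
| north-west | 120 | 86 | 86 | 3 |

(scatter of a reading: 1.5 percentage points)

- amounts and yields of product count crystals too
- given per volume of solution although it is solid: crystals
- reactions considered so far: substrate + free catalyst -> catalyst intermediate; catalyst intermediate <-> free catalyst + product; crystals <-> product; substrate <-> dormant form

* amount of product and crystals together at 2.5 min, in percent of the substrate charged
* concentration of product in solution at 2.5 min, in percent of saturation

Two times are compared: the flask's 150 s and t*, the north-east time with the same catalyst loading multiplied by time (time normalised to loading), 107 s. Their ratio is 0.714. The north-west reading at 20.0 s tests this rule, with substrate the same 0.029 M in both runs: its t* is 31.4 s, and its 33% of product stands beside the north-east 30% at 30.0 s.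

Reading the north-east run between 80.0 s and 120 s at t*, this reckoning commits to 73.5% of product with crystals. Going round once more, the gap in the balance, what product and substrate leave of the charge, reads at 10.0 s 9.00% north-east and 10.0% north-west, so within the scatter that early gap seems to follow plain time. The flask's plain time is longer than t*, so more of its charge may sit in that gap, and its product with crystals may stand slightly below this reckoning.

The forecast gives 73% and 115% of saturation, “though this is poorly determined”.

The flask gives 71.6% and 133% of saturation, with 21.2% of the charge in dormant form at 2.50 min.

substrate + free catalyst → catalyst intermediate (k = 270 /M/s); catalyst intermediate ⇌ free catalyst + product (K = 0.210 M, k = 2.00 /s); crystals ⇌ product, rate k3*(cs3 - [product]) while solid is left; crystals form when [product] > cs3 (solubility = 0.540 mM, k = 0.360 /s); substrate ⇌ dormant form (K = 1.20, k = 0.0130 /s) The reading at t* stands 1.9 percentage points above the flask. A neighbour charged with 0.12 mol% of free catalyst has t* = 25.7 s, where the north-east run between 10.0 s and 30.0 s reads 25.9%, and that neighbour gives 23.5%.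

The runs were computed for substances that don't exist; noise was put on by code.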